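## Retrosynthetic overview

1. Ring numbering: C1 is the ring CH that carries the side chain, C4 carries CH2OH, C8 and C12 carry CH3. The single 14-membered ring is closed at C13–C14 by intramolecular alkylation of a C14 α-sulfonyl carbanion with the C13 (Z)-allylic bromide.
2. The open chain comes from a Z-selective Wittig union at C3=C4 of phosphonium fragment A (C14, C1–C3, side chain) with α-benzyloxy ketone fragment B (C4–C13).
3. Fragment A comes from geraniol: Sharpless epoxidation, then vinyl-cuprate opening at the epoxide CH, sets both stereocentres. The vinyl group becomes C2–C3 and the CH2OH becomes CH2SO2Ph (C14).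
4. Fragment B comes from geranyl acetate (7E olefin), a Still–Gennari olefination (11Z olefin) and an acetoacetic ester alkylation/decarboxylation (C4, C5, CH2OBn).
5. The ring is formed once, at step 20, after all three ring olefins are in place. One dissolving-metal step then removes sulfone and benzyl, and fluoride removes the silyl ether.

Assumption: vinylmagnesium bromide solution (3) and the Still–Gennari propionate reagent (15) are bought; the target is the single enantiomer drawn in the SMILES, (1R) at the ring CH and (2R) at the carbinol.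

## Route

**Step 1**
Reactants: 1 geraniol
Product: 2 [(2R,3R)-3-methyl-3-(4-methylpent-3-en-1-yl)oxiran-2-yl]methanol
Conditions: Ti(OiPr)4 (5 mol%), D-(−)-diethyl tartrate (6 mol%), t-BuOOH, 4 Å MS, CH2Cl2, −20 °C
Reagents that add atoms: tert-butyl hydroperoxide, CC(C)(C)OO
Why: Sharpless asymmetric epoxidation with the D-(−)-tartrate ligand oxidises only the allylic-alcohol alkene and fixes both epoxide carbons as (2R,3R), which become the two stereocentres of the target.

**Step 2**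
Reactants: 2 [(2R,3R)-3-methyl-3-(4-methylpent-3-en-1-yl)oxiran-2-yl]methanol; 3 vinylmagnesium bromide
Product: 4 (2S,3R)-2-ethenyl-3,7-dimethyloct-6-ene-1,3-diol
Conditions: CH2=CHMgBr (5 equiv), CuI (0.3 equiv), THF, −40 → −10 °C; then sat. aq NH4Cl
Reagents that add atoms: none
Why: Copper-catalysed SN2 epoxide opening occurs at the only accessible carbon (C2, since C3 is fully substituted) with inversion, setting the CH stereocentre (ring C1) next to the retained tertiary carbinol.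

**Step 3**
Reactants: 4 (2S,3R)-2-ethenyl-3,7-dimethyloct-6-ene-1,3-diol
Product: 5 (3R,4R)-4,8-dimethyl-3-[(phenylsulfanyl)methyl]nona-1,7-dien-4-ol
Conditions: PhSSPh (1.5 equiv), n-Bu3P (1.5 equiv), pyridine, rt → 50 °C
Reagents that add atoms: diphenyl disulfide, c1ccc(cc1)SSc1ccccc1
Why: Hata (Mukaiyama-type redox condensation) sulfenylation converts only the primary alcohol, through its alkoxyphosphonium salt, into the phenyl sulfide; the tertiary alcohol does not react.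

**Step 4**
Reactants: 5 (3R,4R)-4,8-dimethyl-3-[(phenylsulfanyl)methyl]nona-1,7-dien-4-ol
Product: 6 triethyl{[(3R,4R)-4,8-dimethyl-3-[(phenylsulfanyl)methyl]nona-1,7-dien-4-yl]oxy}silane
Conditions: TESOTf (1.5 equiv), 2,6-lutidine (3 equiv), CH2Cl2, −78 → 0 °C
Reagents that add atoms: triethylsilyl trifluoromethanesulfonate, CC[Si](CC)(CC)OS(=O)(=O)C(F)(F)F
Why: Silyl triflate silylation protects the hindered tertiary alcohol, which would otherwise direct epoxidation in step 5 and cyclise onto the iodide of step 7.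

**Step 5**
Reactants: 6 triethyl{[(3R,4R)-4,8-dimethyl-3-[(phenylsulfanyl)methyl]nona-1,7-dien-4-yl]oxy}silane
Product: 7 triethyl{[(3R,4R)-4,8-dimethyl-3-[(phenylsulfonyl)methyl]nona-1,7-dien-4-yl]oxy}silane
Conditions: (NH4)6Mo7O24·4H2O (10 mol%), 30% aq H2O2 (5 equiv), EtOH/THF, 0 °C → rt
Reagents that add atoms: hydrogen peroxide, OO
Why: Molybdate-catalysed sulfide-to-sulfone oxidation is much faster at sulfur than epoxidation of unactivated alkenes, so both C=C bonds survive.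

**Step 6**
Reactants: 7 triethyl{[(3R,4R)-4,8-dimethyl-3-[(phenylsulfonyl)methyl]nona-1,7-dien-4-yl]oxy}silane
Product: 9 (3R,4R)-4,8-dimethyl-3-[(phenylsulfonyl)methyl]-4-[(triethylsilyl)oxy]non-7-en-1-ol, via B-alkyl-9-BBN adduct 8 (not isolated)
Conditions: 9-BBN (2 equiv), THF, 0 °C → rt; then 3 M NaOH, 30% H2O2, 0 °C → rt
Reagents that add atoms: hydrogen peroxide, OO (hydroxyl oxygen of 9); 9-borabicyclo[3.3.1]nonane, B1C2CCCC1CCC2 (boron framework of 8 only)
Why: Anti-Markovnikov hydroboration–oxidation with 9-BBN reacts only at the monosubstituted vinyl group and leaves the trisubstituted alkene, giving the C2–C3 arm.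

**Step 7**
Reactants: 9 (3R,4R)-4,8-dimethyl-3-[(phenylsulfonyl)methyl]-4-[(triethylsilyl)oxy]non-7-en-1-ol
Product: 10 triethyl{[(3R,4R)-1-iodo-4,8-dimethyl-3-[(phenylsulfonyl)methyl]non-7-en-4-yl]oxy}silane
Conditions: I2, PPh3, imidazole, CH2Cl2, 0 °C → rt
Reagents that add atoms: iodine, II
Why: Appel-type iodination (Garegg conditions) converts the unhindered primary alcohol to the iodide by SN2 under neutral conditions.

**Step 8**
Reactants: 10 triethyl{[(3R,4R)-1-iodo-4,8-dimethyl-3-[(phenylsulfonyl)methyl]non-7-en-4-yl]oxy}silane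
Product: 11 {(3R,4R)-4,8-dimethyl-3-[(phenylsulfonyl)methyl]-4-[(triethylsilyl)oxy]non-7-en-1-yl}(triphenyl)phosphonium iodide
Conditions: PPh3 (3 equiv), MeCN, 80 °C, 48 h
Reagents that add atoms: triphenylphosphine, c1ccc(cc1)P(c1ccccc1)c1ccccc1
Why: SN2 quaternisation of triphenylphosphine by the primary iodide gives the Wittig salt (fragment A).

**Step 9**
Reactants: 12 geranyl acetate
Product: 13 (2E)-5-(3,3-dimethyloxiran-2-yl)-3-methylpent-2-en-1-yl acetate (racemic)
Conditions: mCPBA (1.05 equiv), CH2Cl2, 0 °C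
Reagents that add atoms: 3-chloroperoxybenzoic acid, OOC(=O)c1cccc(Cl)c1
Why: Prilezhaev epoxidation takes the electron-rich remote alkene in preference to the alkene deactivated by the allylic acetate.

**Step 10**
Reactants: 13 (2E)-5-(3,3-dimethyloxiran-2-yl)-3-methylpent-2-en-1-yl acetate
Product: 14 (2E)-3-methyl-6-oxohex-2-en-1-yl acetate
Conditions: H5IO6 (1.2 equiv), THF/H2O, 0 °C
Reagents that add atoms: none
Why: Periodic acid hydrolyses the epoxide and cleaves the resulting glycol (Malaprade cleavage), excising acetone and leaving the C11 aldehyde with the 7E alkene untouched.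

**Step 11**
Reactants: 14 (2E)-3-methyl-6-oxohex-2-en-1-yl acetate; 15 ethyl 2-[bis(2,2,2-trifluoroethoxy)phosphoryl]propanoate
Product: 16 ethyl (2Z,6E)-8-(acetyloxy)-2,6-dimethylocta-2,6-dienoate
Conditions: 15 (1.1 equiv), KHMDS (1.1 equiv), 18-crown-6 (3 equiv), THF, −78 °C
Reagents that add atoms: none
Why: Still–Gennari olefination (Z-selective Horner–Wadsworth–Emmons) collapses the kinetic adduct quickly and places the chain cis to the ester, giving the 11Z trisubstituted alkene.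

**Step 12**
Reactants: 16 ethyl (2Z,6E)-8-(acetyloxy)-2,6-dimethylocta-2,6-dienoate
Product: 17 ethyl (2Z,6E)-8-hydroxy-2,6-dimethylocta-2,6-dienoate
Conditions: K2CO3 (0.2 equiv), EtOH, 0 °C → rt
Reagents that add atoms: none
Why: Base-catalysed transesterification removes the acetate, while the ethyl enoate is unchanged in ethanol.

**Step 13**
Reactants: 17 ethyl (2Z,6E)-8-hydroxy-2,6-dimethylocta-2,6-dienoate
Product: 18 ethyl (2Z,6E)-8-bromo-2,6-dimethylocta-2,6-dienoate
Conditions: CBr4 (1.3 equiv), PPh3 (1.4 equiv), CH2Cl2, −20 → 0 °C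
Reagents that add atoms: carbon tetrabromide, BrC(Br)(Br)Br
Why: Appel bromination of the primary allylic alcohol proceeds by SN2 without allylic transposition or loss of alkene geometry.

**Step 14**
Reactants: 19 ethyl 4-chloro-3-oxobutanoate; 20 benzyl alcohol
Product: 21 ethyl 4-(benzyloxy)-3-oxobutanoate
Conditions: NaH (2.2 equiv), THF, 0 °C → rt; then dilute aq HCl
Reagents that add atoms: none
Why: Williamson etherification: sodium benzyloxide displaces the primary chloride of the enolised chloro keto ester.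

**Step 15**
Reactants: 18 ethyl (2Z,6E)-8-bromo-2,6-dimethylocta-2,6-dienoate; 21 ethyl 4-(benzyloxy)-3-oxobutanoate
Product: 22 diethyl (4E,8Z)-2-[(benzyloxy)acetyl]-5,9-dimethyldeca-4,8-dienedioate (racemic at C2)
Conditions: 21 (1.3 equiv), NaH (1.2 equiv), THF, 0 °C; then 18, 0 °C → rt
Reagents that add atoms: none
Why: Acetoacetic ester alkylation: the soft β-keto ester enolate attacks the primary allylic bromide at carbon by SN2, forming C5–C6 without touching the enoate or the alkene geometries.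

**Step 16**
Reactants: 22 diethyl (4E,8Z)-2-[(benzyloxy)acetyl]-5,9-dimethyldeca-4,8-dienedioate
Product: 23 ethyl (2Z,6E)-11-(benzyloxy)-2,6-dimethyl-10-oxoundeca-2,6-dienoate
Conditions: LiCl (3 equiv), H2O (2 equiv), DMSO, 140 °C
Reagents that add atoms: none
Why: Krapcho dealkoxycarbonylation removes only the activated β-keto ester group under neutral conditions and leaves the conjugated ethyl ester, giving the α-benzyloxy ketone (fragment B).

**Step 17**
Reactants: 11 {(3R,4R)-4,8-dimethyl-3-[(phenylsulfonyl)methyl]-4-[(triethylsilyl)oxy]non-7-en-1-yl}(triphenyl)phosphonium iodide; 23 ethyl (2Z,6E)-11-(benzyloxy)-2,6-dimethyl-10-oxoundeca-2,6-dienoate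
Product: 25 ethyl (2Z,6E,10Z,13R,14R)-10-[(benzyloxy)methyl]-2,6,14,18-tetramethyl-13-[(phenylsulfonyl)methyl]-14-[(triethylsilyl)oxy]nonadeca-2,6,10,17-tetraenoate, via phosphonium ylide 24 (not isolated)
Conditions: KHMDS (1.0 equiv per 11), THF, −78 → 0 °C; then 23, THF/HMPA, −78 °C → rt
Reagents that add atoms: none
Why: Wittig olefination of a non-stabilised, lithium-free ylide with an α-alkoxy ketone places the ylide substituent cis to the alkoxymethyl arm, giving the C3=C4 alkene with C2 cis to CH2OBn; the phosphonium CH2 is far more acidic than the sulfone CH2, so only the ylide forms.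

**Step 18**
Reactants: 25 ethyl (2Z,6E,10Z,13R,14R)-10-[(benzyloxy)methyl]-2,6,14,18-tetramethyl-13-[(phenylsulfonyl)methyl]-14-[(triethylsilyl)oxy]nonadeca-2,6,10,17-tetraenoate
Product: 26 (2Z,6E,10Z,13R,14R)-10-[(benzyloxy)methyl]-2,6,14,18-tetramethyl-13-[(phenylsulfonyl)methyl]-14-[(triethylsilyl)oxy]nonadeca-2,6,10,17-tetraen-1-ol
Conditions: DIBAL-H (2.5 equiv), CH2Cl2, −78 °C; Rochelle salt work-up
Reagents that add atoms: none
Why: Hydride 1,2-reduction of the enoate gives the (Z)-allylic alcohol; sulfone, silyl ether and benzyl ether are inert.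

**Step 19**
Reactants: 26 (2Z,6E,10Z,13R,14R)-10-[(benzyloxy)methyl]-2,6,14,18-tetramethyl-13-[(phenylsulfonyl)methyl]-14-[(triethylsilyl)oxy]nonadeca-2,6,10,17-tetraen-1-ol
Product: 27 (2Z,6E,10Z,13R,14R)-10-[(benzyloxy)methyl]-1-bromo-2,6,14,18-tetramethyl-13-[(phenylsulfonyl)methyl]-14-[(triethylsilyl)oxy]nonadeca-2,6,10,17-tetraene
Conditions: CBr4 (1.3 equiv), PPh3 (1.4 equiv), CH2Cl2, −20 °C; used at once
Reagents that add atoms: carbon tetrabromide, BrC(Br)(Br)Br
Why: Appel bromination gives the primary (Z)-allylic bromide by SN2 with the alkene geometry retained.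

**Step 20**
Reactants: 27 (2Z,6E,10Z,13R,14R)-10-[(benzyloxy)methyl]-1-bromo-2,6,14,18-tetramethyl-13-[(phenylsulfonyl)methyl]-14-[(triethylsilyl)oxy]nonadeca-2,6,10,17-tetraene
Product: 28 triethyl({(2R)-2-[(1R,3Z,7E,11Z)-4-[(benzyloxy)methyl]-8,12-dimethyl-14-(phenylsulfonyl)cyclotetradeca-3,7,11-trien-1-yl]-6-methylhept-5-en-2-yl}oxy)silane (C14 epimers)
Conditions: LDA (1.5 equiv, commercial solution), THF, −40 °C, 27 added over 8 h by syringe pump (final 1 mM); then 0 °C
Reagents that add atoms: none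
Why: Intramolecular SN2 alkylation of the α-sulfonyl carbanion at the primary allylic bromide closes the 14-membered ring at high dilution; all three ring alkenes are already fixed and the new C14 centre is removed in step 21.

**Step 21**
Reactants: 28 triethyl({(2R)-2-[(1R,3Z,7E,11Z)-4-[(benzyloxy)methyl]-8,12-dimethyl-14-(phenylsulfonyl)cyclotetradeca-3,7,11-trien-1-yl]-6-methylhept-5-en-2-yl}oxy)silane
Product: 29 {(2R)-2-[(1R,3Z,7E,11Z)-4-(hydroxymethyl)-8,12-dimethylcyclotetradeca-3,7,11-trien-1-yl]-6-methylhept-5-en-2-yl} triethylsilyl ether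
Conditions: Li (20 equiv), NH3(l)/THF 4:1, −78 °C, 30 min; then solid NH4Cl
Reagents that add atoms: none
Why: Dissolving-metal (Birch-type) reduction cleaves the alkyl–sulfonyl bond and the benzyl ether in one operation, while isolated trisubstituted alkenes and the silyl ether are not reduced.

**Step 22**
Reactants: 29 {(2R)-2-[(1R,3Z,7E,11Z)-4-(hydroxymethyl)-8,12-dimethylcyclotetradeca-3,7,11-trien-1-yl]-6-methylhept-5-en-2-yl} triethylsilyl ether
Product: 30 (2R)-2-[(1R,3Z,7E,11Z)-4-(hydroxymethyl)-8,12-dimethylcyclotetradeca-3,7,11-trien-1-yl]-6-methylhept-5-en-2-ol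
Conditions: TBAF (3 equiv), THF, rt → 45 °C
Reagents that add atoms: none
Why: Fluoride-mediated desilylation frees the tertiary alcohol under non-acidic conditions that do not disturb the allylic alcohol or the alkenes.

## Compound list

1 | geraniol, (2E)-3,7-dimethylocta-2,6-dien-1-ol | CC(C)=CCC/C(C)=C/CO | starting material
2 | [(2R,3R)-3-methyl-3-(4-methylpent-3-en-1-yl)oxiran-2-yl]methanol | OC[C@H]1O[C@]1(C)CCC=C(C)C | intermediate
3 | vinylmagnesium bromide | C=C[Mg]Br | starting material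
4 | (2S,3R)-2-ethenyl-3,7-dimethyloct-6-ene-1,3-diol | OC[C@@H]([C@](C)(O)CCC=C(C)C)C=C | intermediate
5 | (3R,4R)-4,8-dimethyl-3-[(phenylsulfanyl)methyl]nona-1,7-dien-4-ol | c1ccccc1SC[C@@H]([C@](C)(O)CCC=C(C)C)C=C | intermediate
6 | triethyl{[(3R,4R)-4,8-dimethyl-3-[(phenylsulfanyl)methyl]nona-1,7-dien-4-yl]oxy}silane | c1ccccc1SC[C@@H]([C@](C)(O[Si](CC)(CC)CC)CCC=C(C)C)C=C | intermediate
7 | triethyl{[(3R,4R)-4,8-dimethyl-3-[(phenylsulfonyl)methyl]nona-1,7-dien-4-yl]oxy}silane | O=S(=O)(c1ccccc1)C[C@@H]([C@](C)(O[Si](CC)(CC)CC)CCC=C(C)C)C=C | intermediate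
8 | 9-{(3R,4R)-4,8-dimethyl-3-[(phenylsulfonyl)methyl]-4-[(triethylsilyl)oxy]non-7-en-1-yl}-9-borabicyclo[3.3.1]nonane | O=S(=O)(c1ccccc1)C[C@@H]([C@](C)(O[Si](CC)(CC)CC)CCC=C(C)C)CCB1C2CCCC1CCC2 | intermediate
9 | (3R,4R)-4,8-dimethyl-3-[(phenylsulfonyl)methyl]-4-[(triethylsilyl)oxy]non-7-en-1-ol | O=S(=O)(c1ccccc1)C[C@@H]([C@](C)(O[Si](CC)(CC)CC)CCC=C(C)C)CCO | intermediate
10 | triethyl{[(3R,4R)-1-iodo-4,8-dimethyl-3-[(phenylsulfonyl)methyl]non-7-en-4-yl]oxy}silane | O=S(=O)(c1ccccc1)C[C@@H]([C@](C)(O[Si](CC)(CC)CC)CCC=C(C)C)CCI | intermediate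
11 | {(3R,4R)-4,8-dimethyl-3-[(phenylsulfonyl)methyl]-4-[(triethylsilyl)oxy]non-7-en-1-yl}(triphenyl)phosphonium iodide | O=S(=O)(c1ccccc1)C[C@@H]([C@](C)(O[Si](CC)(CC)CC)CCC=C(C)C)CC[P+](c1ccccc1)(c1ccccc1)c1ccccc1.[I-] | intermediate
12 | geranyl acetate, (2E)-3,7-dimethylocta-2,6-dien-1-yl acetate | CC(=O)OC/C=C(\C)CCC=C(C)C | starting material
13 | (2E)-5-(3,3-dimethyloxiran-2-yl)-3-methylpent-2-en-1-yl acetate (racemic) | CC(=O)OC/C=C(\C)CCC1OC1(C)C | intermediate
14 | (2E)-3-methyl-6-oxohex-2-en-1-yl acetate | CC(=O)OC/C=C(\C)CCC=O | intermediate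
15 | ethyl 2-[bis(2,2,2-trifluoroethoxy)phosphoryl]propanoate | CCOC(=O)C(C)P(=O)(OCC(F)(F)F)OCC(F)(F)F | starting material
16 | ethyl (2Z,6E)-8-(acetyloxy)-2,6-dimethylocta-2,6-dienoate | CCOC(=O)/C(C)=C\CC/C(C)=C/COC(C)=O | intermediate
17 | ethyl (2Z,6E)-8-hydroxy-2,6-dimethylocta-2,6-dienoate | CCOC(=O)/C(C)=C\CC/C(C)=C/CO | intermediate
18 | ethyl (2Z,6E)-8-bromo-2,6-dimethylocta-2,6-dienoate | CCOC(=O)/C(C)=C\CC/C(C)=C/CBr | intermediate
19 | ethyl 4-chloro-3-oxobutanoate | CCOC(=O)CC(=O)CCl | starting material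
20 | benzyl alcohol | OCc1ccccc1 | starting material
21 | ethyl 4-(benzyloxy)-3-oxobutanoate | CCOC(=O)CC(=O)COCc1ccccc1 | intermediate
22 | diethyl (4E,8Z)-2-[(benzyloxy)acetyl]-5,9-dimethyldeca-4,8-dienedioate (racemic) | CCOC(=O)/C(C)=C\CC/C(C)=C/CC(C(=O)OCC)C(=O)COCc1ccccc1 | intermediate
23 | ethyl (2Z,6E)-11-(benzyloxy)-2,6-dimethyl-10-oxoundeca-2,6-dienoate | CCOC(=O)/C(C)=C\CC/C(C)=C/CCC(=O)COCc1ccccc1 | intermediate
24 | phosphonium ylide from 11: {(3R,4R)-4,8-dimethyl-3-[(phenylsulfonyl)methyl]-4-[(triethylsilyl)oxy]non-7-en-1-ylidene}(triphenyl)phosphorane | O=S(=O)(c1ccccc1)C[C@@H]([C@](C)(O[Si](CC)(CC)CC)CCC=C(C)C)CC=P(c1ccccc1)(c1ccccc1)c1ccccc1 | intermediate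
25 | ethyl (2Z,6E,10Z,13R,14R)-10-[(benzyloxy)methyl]-2,6,14,18-tetramethyl-13-[(phenylsulfonyl)methyl]-14-[(triethylsilyl)oxy]nonadeca-2,6,10,17-tetraenoate | O=S(=O)(c1ccccc1)C[C@@H]([C@](C)(O[Si](CC)(CC)CC)CCC=C(C)C)C/C=C(\COCc1ccccc1)CC/C=C(\C)CC/C=C(/C)C(=O)OCC | intermediate
26 | (2Z,6E,10Z,13R,14R)-10-[(benzyloxy)methyl]-2,6,14,18-tetramethyl-13-[(phenylsulfonyl)methyl]-14-[(triethylsilyl)oxy]nonadeca-2,6,10,17-tetraen-1-ol | O=S(=O)(c1ccccc1)C[C@@H]([C@](C)(O[Si](CC)(CC)CC)CCC=C(C)C)C/C=C(\COCc1ccccc1)CC/C=C(\C)CC/C=C(/C)CO | intermediate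
27 | (2Z,6E,10Z,13R,14R)-10-[(benzyloxy)methyl]-1-bromo-2,6,14,18-tetramethyl-13-[(phenylsulfonyl)methyl]-14-[(triethylsilyl)oxy]nonadeca-2,6,10,17-tetraene | O=S(=O)(c1ccccc1)C[C@@H]([C@](C)(O[Si](CC)(CC)CC)CCC=C(C)C)C/C=C(\COCc1ccccc1)CC/C=C(\C)CC/C=C(/C)CBr | intermediate
28 | triethyl({(2R)-2-[(1R,3Z,7E,11Z)-4-[(benzyloxy)methyl]-8,12-dimethyl-14-(phenylsulfonyl)cyclotetradeca-3,7,11-trien-1-yl]-6-methylhept-5-en-2-yl}oxy)silane (C14 epimers) | O=S(=O)(c1ccccc1)C1[C@@H]([C@](C)(O[Si](CC)(CC)CC)CCC=C(C)C)C/C=C(\COCc2ccccc2)CC/C=C(\C)CC/C=C(/C)C1 | intermediate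
29 | {(2R)-2-[(1R,3Z,7E,11Z)-4-(hydroxymethyl)-8,12-dimethylcyclotetradeca-3,7,11-trien-1-yl]-6-methylhept-5-en-2-yl} triethylsilyl ether | CC(C)=CCC[C@@](C)(O[Si](CC)(CC)CC)[C@H]1C/C=C(\CO)CC/C=C(\C)CC/C=C(/C)CC1 | intermediate
30 | (2R)-2-[(1R,3Z,7E,11Z)-4-(hydroxymethyl)-8,12-dimethylcyclotetradeca-3,7,11-trien-1-yl]-6-methylhept-5-en-2-ol | CC(C)=CCC[C@@](C)(O)[C@H]1C/C=C(\CO)CC/C=C(\C)CC/C=C(/C)CC1 | target

## Step count and risks

Total step count: 22.
Longest linear sequence: 14 steps (steps 1–8, then 17–22). The fragment B branch is 13 steps (9–13, 15–22) and the keto ester branch starts at step 14.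

Three steps most likely to fail:

**Step 20 (macrocyclisation).** The carbanion is hard, sits next to a congested centre, and competes with elimination and oligomerisation. The fallback keeps the same ring bond but switches to a soft, doubly stabilised nucleophile under carbonate conditions. It sets out from allylic alcohol 26 and comes back at macrocycle 28. Alcohol 26 is converted with MsCl, LiCl and 2,4,6-collidine in DMF at 0 °C into the less reactive allylic chloride F1. The sulfone is C-acylated (LDA 2.1 equiv, THF, −78 °C, then ClCO2Me) to give the α-sulfonyl methyl ester F2. Slow addition of F2 to Cs2CO3 and catalytic NaI in MeCN at 60 °C closes the ring to the macrocyclic sulfonyl ester F3. Krapcho demethoxycarbonylation (LiCl, wet DMSO, 140 °C) then returns sulfone 28.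

**Step 17 (Wittig union).** The Z preference of α-alkoxy ketones may erode with the longer ketone arm, and the ylide can enolise the ketone. The fallback builds the chain linearly on fragment A with sigmatropic control of both new alkenes. It sets out from alcohol 9 and comes back at ester 25, without needing 10, 11 or 23. Dess–Martin oxidation gives aldehyde F4. Addition of 2-bromoallyl benzyl ether mediated by CrCl2 with catalytic NiCl2 in DMF gives allylic alcohol F5. Johnson–Claisen rearrangement (MeC(OEt)3, catalytic EtCO2H, 135 °C) gives ester F6, with C2 trans to the new chain and cis to CH2OBn through the chair transition state. DIBAL-H at −78 °C gives aldehyde F7, and CrCl2/NiCl2 addition of 2-bromopropene gives allylic alcohol F8. A second Johnson–Claisen rearrangement gives ester F9 with the 7E alkene, and DIBAL-H gives aldehyde F10. Still–Gennari olefination of F10 with 15 (KHMDS, 18-crown-6, THF, −78 °C) gives 25.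

**Step 2 (epoxide opening).** The attacked carbon is flanked by a fully substituted epoxide carbon, so the cuprate may be sluggish and the magnesium salts may cause rearrangement. The fallback introduces the two carbons as a small acetylide on a protected substrate. It sets out from epoxide 2 and comes back at diol 4. TBSCl and imidazole give silyl ether F11. Lithium acetylide–ethylenediamine complex in DMSO at rt → 45 °C opens the epoxide at the CH carbon with inversion to alkynyl alcohol F12. Semi-hydrogenation (H2, Pd/CaCO3 poisoned with Pb(OAc)2, quinoline) gives vinyl alcohol F13, and TBAF gives 4.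

## Further compounds

F1 | step 20 | (2Z,6E,10Z,13R,14R)-10-[(benzyloxy)methyl]-1-chloro-2,6,14,18-tetramethyl-13-[(phenylsulfonyl)methyl]-14-[(triethylsilyl)oxy]nonadeca-2,6,10,17-tetraene | O=S(=O)(c1ccccc1)C[C@@H]([C@](C)(O[Si](CC)(CC)CC)CCC=C(C)C)C/C=C(\COCc1ccccc1)CC/C=C(\C)CC/C=C(/C)CCl
F2 | step 20 | methyl (3R,5Z,9E,13Z)-6-[(benzyloxy)methyl]-15-chloro-10,14-dimethyl-3-{(2R)-6-methyl-2-[(triethylsilyl)oxy]hept-5-en-2-yl}-2-(phenylsulfonyl)pentadeca-5,9,13-trienoate (C2 epimers) | COC(=O)C(S(=O)(=O)c1ccccc1)[C@@H]([C@](C)(O[Si](CC)(CC)CC)CCC=C(C)C)C/C=C(\COCc1ccccc1)CC/C=C(\C)CC/C=C(/C)CCl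
F3 | step 20 | methyl (3Z,7E,11Z,14R)-11-[(benzyloxy)methyl]-3,7-dimethyl-14-{(2R)-6-methyl-2-[(triethylsilyl)oxy]hept-5-en-2-yl}-1-(phenylsulfonyl)cyclotetradeca-3,7,11-triene-1-carboxylate (C1 epimers) | COC(=O)C1(S(=O)(=O)c2ccccc2)[C@@H]([C@](C)(O[Si](CC)(CC)CC)CCC=C(C)C)C/C=C(\COCc2ccccc2)CC/C=C(\C)CC/C=C(/C)C1
F4 | step 17 | (3R,4R)-4,8-dimethyl-3-[(phenylsulfonyl)methyl]-4-[(triethylsilyl)oxy]non-7-enal | O=S(=O)(c1ccccc1)C[C@@H]([C@](C)(O[Si](CC)(CC)CC)CCC=C(C)C)CC=O
F5 | step 17 | (5R,6R)-2-[(benzyloxy)methyl]-6,10-dimethyl-5-[(phenylsulfonyl)methyl]-6-[(triethylsilyl)oxy]undeca-1,9-dien-3-ol (C3 epimers) | O=S(=O)(c1ccccc1)C[C@@H]([C@](C)(O[Si](CC)(CC)CC)CCC=C(C)C)CC(O)C(=C)COCc1ccccc1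
F6 | step 17 | ethyl (4Z,7R,8R)-4-[(benzyloxy)methyl]-8,12-dimethyl-7-[(phenylsulfonyl)methyl]-8-[(triethylsilyl)oxy]trideca-4,11-dienoate | O=S(=O)(c1ccccc1)C[C@@H]([C@](C)(O[Si](CC)(CC)CC)CCC=C(C)C)C/C=C(\COCc1ccccc1)CCC(=O)OCC
F7 | step 17 | (4Z,7R,8R)-4-[(benzyloxy)methyl]-8,12-dimethyl-7-[(phenylsulfonyl)methyl]-8-[(triethylsilyl)oxy]trideca-4,11-dienal | O=S(=O)(c1ccccc1)C[C@@H]([C@](C)(O[Si](CC)(CC)CC)CCC=C(C)C)C/C=C(\COCc1ccccc1)CCC=O
F8 | step 17 | (6Z,9R,10R)-6-[(benzyloxy)methyl]-2,10,14-trimethyl-9-[(phenylsulfonyl)methyl]-10-[(triethylsilyl)oxy]pentadeca-1,6,13-trien-3-ol (C3 epimers) | O=S(=O)(c1ccccc1)C[C@@H]([C@](C)(O[Si](CC)(CC)CC)CCC=C(C)C)C/C=C(\COCc1ccccc1)CCC(O)C(C)=C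
F9 | step 17 | ethyl (4E,8Z,11R,12R)-8-[(benzyloxy)methyl]-4,12,16-trimethyl-11-[(phenylsulfonyl)methyl]-12-[(triethylsilyl)oxy]heptadeca-4,8,15-trienoate | O=S(=O)(c1ccccc1)C[C@@H]([C@](C)(O[Si](CC)(CC)CC)CCC=C(C)C)C/C=C(\COCc1ccccc1)CC/C=C(\C)CCC(=O)OCC
F10 | step 17 | (4E,8Z,11R,12R)-8-[(benzyloxy)methyl]-4,12,16-trimethyl-11-[(phenylsulfonyl)methyl]-12-[(triethylsilyl)oxy]heptadeca-4,8,15-trienal | O=S(=O)(c1ccccc1)C[C@@H]([C@](C)(O[Si](CC)(CC)CC)CCC=C(C)C)C/C=C(\COCc1ccccc1)CC/C=C(\C)CCC=O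
F11 | step 2 | tert-butyl(dimethyl){[(2R,3R)-3-methyl-3-(4-methylpent-3-en-1-yl)oxiran-2-yl]methoxy}silane | CC(C)(C)[Si](C)(C)OC[C@H]1O[C@]1(C)CCC=C(C)C
F12 | step 2 | (2S,3R)-1-{[tert-butyl(dimethyl)silyl]oxy}-2-ethynyl-3,7-dimethyloct-6-en-3-ol | CC(C)(C)[Si](C)(C)OC[C@@H]([C@](C)(O)CCC=C(C)C)C#C
F13 | step 2 | (2S,3R)-1-{[tert-butyl(dimethyl)silyl]oxy}-2-ethenyl-3,7-dimethyloct-6-en-3-ol | CC(C)(C)[Si](C)(C)OC[C@@H]([C@](C)(O)CCC=C(C)C)C=C
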